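**Assumptions.** Atom labels follow iridoid numbering: C1 acetal, C3=C4 enol ether, C5=C6, C7 carbinol, C8 tertiary carbinol, C9 ring fusion, C10 and C11 the CH2O arms. β is the face of H‑9. Centres written without a descriptor (C7 up to step 12, C4 in steps 10–12) are carried as mixtures on purpose, because both are destroyed later.

## Retrosynthetic overview
1. The target comes from an 8‑OH‑directed 1,2‑reduction of 7‑ketone 18 in the last step (sets C7). Ketone 18 comes from anomeric isovalerylation of lactol 17 (sets C1). The labile dienol ether/allylic alcohol therefore appears only in the final flask.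
2. Ring B is the key gamble. Triple oxidation of tetraol 16 gives a keto‑dialdehyde that should close itself, by vinylogous enolisation and lactolisation, into a push–pull 7‑oxo iridoid.
3. Ring A and C11 come from ring‑closing enyne metathesis of 1,6‑enyne 12 (methylene transfer to C4), followed by terminal hydroboration.
4. C8 and C9 come from one reagent‑controlled operation: Sharpless epoxide 6, later opened at C9 by an alkynylalane with inversion. C7 is left stereorandom.
5. The olefin geometry comes from trans‑hydrostannation and Stille coupling of 2‑butyne‑1,4‑diol. Ring order is A (step 9), then B (step 13). Deliberately avoided: genipin/valtrate semisynthesis, late spiro‑epoxide opening, and Pauson–Khand or organocatalytic iridoid cores.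

## Route

**Step 1**
Reactants: 1, 2‑butyne‑1,4‑diol
Product: 2, 4‑(tert‑butyldimethylsilyloxy)but‑2‑yn‑1‑ol
Conditions: NaH (1.0 equiv), THF, 0 °C; TBSCl (1.0 equiv), rt
Reagents that add atoms: TBSCl, CC(C)(C)[Si](C)(C)Cl
Why: Silylation of the sparingly soluble mono‑alkoxide stops at the mono‑ether and differentiates the future C1 terminus (OTBS) from the future C10 terminus (free OH); no stereocentre is formed.

**Step 2**
Reactants: 2
Product: 3, (Z)‑4‑(TBSO)‑2‑(tributylstannyl)but‑2‑en‑1‑ol (Sn cis to CH2OTBS, H cis to CH2OH)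
Conditions: Bu3SnH, [Cp*RuCl]4 (2 mol %), CH2Cl2, rt
Reagents that add atoms: tributyltin hydride, CCCC[SnH](CCCC)CCCC
Why: In this hydroxyl‑directed Ru‑catalysed trans‑hydrostannation an OH···Cl–Ru hydrogen bond puts tin on the alkyne carbon next to the free carbinol and H adds anti, giving the olefin geometry (C1 cis to the future C7) that later becomes the C8/C9 relative configuration.

**Step 3**
Reactants: 3; 4, vinyl bromide
Product: 5, (E)‑4‑(TBSO)‑2‑vinylbut‑2‑en‑1‑ol (the two CH2O arms trans)
Conditions: Pd(PPh3)4 (5 mol %), CuTC, [Bu4N][Ph2PO2], DMF, rt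
Reagents that add atoms: vinyl bromide (4), C=CBr
Why: Copper‑assisted Stille coupling proceeds with retention of alkene geometry and tolerates the free OH and the silyl ether, installing a vinyl group that serves as the masked C7 aldehyde.

**Step 4**
Reactants: 5
Product: 6, [(2S,3S)‑3‑(TBSOCH2)‑2‑vinyloxiran‑2‑yl]methanol
Conditions: Ti(OiPr)4 (10 mol %), L‑(+)‑DIPT (12 mol %), TBHP, 4 Å MS, CH2Cl2, −25 °C
Reagents that add atoms: tert‑butyl hydroperoxide, CC(C)(C)OO
Why: In this Katsuki–Sharpless epoxidation only the trisubstituted olefin is allylic to the Ti‑bound C10 carbinol, and L‑(+)‑tartrate gives the (2S,3S) sense, which fixes the C8–O bond (kept to the end) and sets C9 up for one inversion.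

**Step 5**
Reactants: 6
Product: 7, (2S,3S)‑3‑(TBSOCH2)‑2‑(hydroxymethyl)oxirane‑2‑carbaldehyde
Conditions: O3, CH2Cl2, −78 °C; PPh3
Reagents that add atoms: ozone, [O-][O+]=O
Why: Criegee ozonolysis cleaves the only remaining C=C and unmasks C7 as an epoxy aldehyde without touching the epoxide, the silyl ether or either stereocentre, and it also removes the allylic activation at C8 before the epoxide is opened.

**Step 6**
Reactants: 7; 8, vinylmagnesium bromide
Product: 9, 1‑[(2R,3S)‑3‑(TBSOCH2)‑2‑(hydroxymethyl)oxiran‑2‑yl]prop‑2‑en‑1‑ol (C7 epimers)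
Conditions: 8 (3 equiv), THF, −78 °C; aq NH4Cl
Reagents that add atoms: vinylmagnesium bromide (8), C=C[Mg]Br
Why: Grignard 1,2‑addition at −78 °C (too cold for Payne migration) adds C6 and the methylene that later becomes C11, and the new C7 carbinol is left unselective because it is oxidised in step 13 and reset in step 15.

**Step 7**
Reactants: 9; 10, tert‑butyldimethyl(prop‑2‑yn‑1‑yloxy)silane
Product: 11, (4R,5R)‑8‑(TBSO)‑5‑(TBSOCH2)‑4‑(hydroxymethyl)oct‑1‑en‑6‑yne‑3,4‑diol (C3 epimers; chain C4 = iridoid C8, chain C5 = iridoid C9)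
Conditions: 10 (4 equiv), n‑BuLi, then Et2AlCl, toluene, 0 °C; add 9, 0 °C → rt
Reagents that add atoms: alkyne 10 (as its Et2Al acetylide), C#CCO[Si](C)(C)C(C)(C)C
Why: In this directed opening of a 2,3‑epoxy alcohol by an alkynylalane both aluminium alkoxides (O7, O10) sit on carbons attached to C8, so the acetylide attacks the distal, less substituted C9 ("C3 attack") by SN2 with inversion, which sets C9 and releases the C8 tertiary OH with retention.

**Step 8**
Reactants: 11
Product: 12, (2R,3R)‑6‑(TBSO)‑3‑(TBSOCH2)‑2‑hydroxy‑2‑(1‑hydroxyprop‑2‑en‑1‑yl)hex‑4‑yn‑1‑yl 3‑methylbutanoate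
Conditions: isovaleryl chloride (1.05 equiv), 2,4,6‑collidine, CH2Cl2, −78 → −40 °C
Reagents that add atoms: isovaleryl chloride, CC(C)CC(=O)Cl
Why: Kinetic acylation with a weak hindered base selects the only primary OH (C10) over the hindered secondary allylic (C7) and tertiary (C8) hydroxyls, placing the first isovalerate without a protecting‑group step.

**Step 9**
Reactants: 12
Product: 13, [(1R,5R)‑1,2‑dihydroxy‑5‑(TBSOCH2)‑4‑(3‑TBSO‑prop‑1‑en‑2‑yl)cyclopent‑3‑en‑1‑yl]methyl 3‑methylbutanoate
Conditions: Grubbs II (5 mol %), ethylene (1 atm), 1,4‑benzoquinone (10 mol %), CH2Cl2, 40 °C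
Reagents that add atoms: none (net cycloisomerisation; ethylene only shuttles the carbene)
Why: Ring‑closing enyne metathesis of a 1,6‑enyne closes in the exo mode to the cyclopentene (C5=C6) and moves the terminal methylene onto C4, forming ring A and the future C11 in one step while both C7 epimers react, free OH groups and the ester are tolerated, and C8/C9 are untouched.

**Step 10**
Reactants: 13
Product: 14, the 4‑(1‑hydroxy‑3‑TBSO‑propan‑2‑yl) analogue of 13
Conditions: 9‑BBN (4 equiv), THF, 0 °C → rt; NaBO3·4H2O, THF/H2O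
Reagents that add atoms: sodium perborate (O source), [Na+].[Na+].O[B-]1(O)OO[B-](O)(O)OO1
Why: In this Brown hydroboration–oxidation bulky 9‑BBN takes the 1,1‑disubstituted diene terminus rather than the trisubstituted ring olefin and adds anti‑Markovnikov, the near‑neutral perborate work‑up spares the ester, and the new C4 centre does not matter because it becomes sp2 in step 13.

**Step 11**
Reactants: 14
Product: 15, the 4‑(1‑acetoxy‑3‑TBSO‑propan‑2‑yl) analogue
Conditions: AcCl (1.05 equiv), 2,4,6‑collidine, CH2Cl2, −78 °C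
Reagents that add atoms: acetyl chloride, CC(=O)Cl
Why: Selective acetylation of the only primary OH installs the C11 acetate, since the other free hydroxyls are secondary allylic or tertiary.

**Step 12**
Reactants: 15
Product: 16, [(1R,5R)‑4‑(1‑acetoxy‑3‑hydroxypropan‑2‑yl)‑1,2‑dihydroxy‑5‑(hydroxymethyl)cyclopent‑3‑en‑1‑yl]methyl 3‑methylbutanoate
Conditions: HF·pyridine, pyridine/THF, 0 °C → rt
Reagents that add atoms: none
Why: Buffered fluoride desilylation frees C1–OH and C3–OH under mildly acidic conditions that suppress acyl migration, and an acetyl shift between the two C4 arms would in any case be degenerate.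

**Step 13 (key step)**
Reactants: 16
Product: 17, [(1R,7R,7aS)‑4‑(acetoxymethyl)‑1,7‑dihydroxy‑6‑oxo‑1,6,7,7a‑tetrahydrocyclopenta[c]pyran‑7‑yl]methyl 3‑methylbutanoate (1β‑OH lactol)
Conditions: (COCl)2 (6 equiv), DMSO (12 equiv), CH2Cl2, −78 °C; i‑Pr2NEt, −78 → −20 °C; pH 7 buffer
Reagents that add atoms: none
Why: Proposed new method: in a triple Swern oxidation all three carbinols are activated before base is added (so no 1,5‑diol → lactone over‑oxidation), giving the 7‑keto‑1,3‑dialdehyde, whose C4–H is α to CHO and vinylogously α to the enone, so it enolises to a vinylogous acid whose enol OH adds to the C1 aldehyde and closes ring B; the closest known chemistry is the iridodial → nepetalactol and genipin dialdehyde ⇌ lactol ring–chain closure (enol ether toward C4, not toward the ring‑fusion carbon) and pseudo‑acid closure of 2‑formylbenzoic acid, with C1–OH expected to adopt the genipin‑type β orientation (H1/H9 trans) and C9, although epimerisable here, already in its thermodynamically preferred arrangement (C1 anti to the larger CH2O‑iVal on C8).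

**Step 14**
Reactants: 17
Product: 18, [(1S,7R,7aS)‑4‑(acetoxymethyl)‑7‑hydroxy‑1‑(3‑methylbutanoyloxy)‑6‑oxo‑1,6,7,7a‑tetrahydrocyclopenta[c]pyran‑7‑yl]methyl 3‑methylbutanoate
Conditions: isovaleric anhydride (1.3 equiv), DMAP (5 mol %), 2,6‑lutidine, CH2Cl2, −20 °C
Reagents that add atoms: isovaleric anhydride, CC(C)CC(=O)OC(=O)CC(C)C
Why: In this anomeric O‑acylation of a mutarotating lactol the dominant, less hindered β‑anomer (OH on the face of H‑9, anti to the C9–C8 bond) is esterified with retention at C1 while the minor anomer re‑equilibrates, the tertiary α‑ketol OH is inert, and the push–pull dienone holds the enol ether and allylic acetate stable.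

**Step 15**
Reactants: 18
Product: 19, [(1S,6S,7R,7aS)‑4‑(acetoxymethyl)‑6,7‑dihydroxy‑1‑(3‑methylbutanoyloxy)‑1,6,7,7a‑tetrahydrocyclopenta[c]pyran‑7‑yl]methyl 3‑methylbutanoate
Conditions: Zn(BH4)2, Et2O, −40 → −20 °C; cold aq NH4Cl
Reagents that add atoms: none
Why: In this chelation‑controlled 1,2‑reduction of an α‑hydroxy enone Zn(II) bridges the α‑face 8‑OH and the C7 carbonyl, activating the deactivated ketone and delivering hydride from the α face (opposite the β‑CH2O‑iVal), which gives the 7β‑OH trans to 8‑OH, and the neutral aprotic medium spares the three esters and the C1 acyloxy‑acetal.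

## Compound list
1 | 2‑butyne‑1,4‑diol | OCC#CCO | starting material
2 | 4‑(TBSO)but‑2‑yn‑1‑ol | OCC#CCO[Si](C)(C)C(C)(C)C | intermediate
3 | (Z)‑4‑(TBSO)‑2‑(tributylstannyl)but‑2‑en‑1‑ol | OC/C(=C/CO[Si](C)(C)C(C)(C)C)[Sn](CCCC)(CCCC)CCCC | intermediate
4 | vinyl bromide | C=CBr | starting material
5 | (E)‑4‑(TBSO)‑2‑vinylbut‑2‑en‑1‑ol | OC/C(C=C)=C/CO[Si](C)(C)C(C)(C)C | intermediate
6 | [(2S,3S)‑3‑(TBSOCH2)‑2‑vinyloxiran‑2‑yl]methanol | OC[C@]1(C=C)O[C@H]1CO[Si](C)(C)C(C)(C)C | intermediate
7 | (2S,3S)‑3‑(TBSOCH2)‑2‑(hydroxymethyl)oxirane‑2‑carbaldehyde | OC[C@]1(C=O)O[C@H]1CO[Si](C)(C)C(C)(C)C | intermediate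
8 | vinylmagnesium bromide | C=C[Mg]Br | starting material
9 | 1‑[(2R,3S)‑3‑(TBSOCH2)‑2‑(hydroxymethyl)oxiran‑2‑yl]prop‑2‑en‑1‑ol (C7 epimers) | OC[C@]1(C(O)C=C)O[C@H]1CO[Si](C)(C)C(C)(C)C | intermediate
10 | tert‑butyldimethyl(prop‑2‑yn‑1‑yloxy)silane | C#CCO[Si](C)(C)C(C)(C)C | starting material
11 | (4R,5R)‑8‑(TBSO)‑5‑(TBSOCH2)‑4‑(hydroxymethyl)oct‑1‑en‑6‑yne‑3,4‑diol | C=CC(O)[C@](O)(CO)[C@@H](CO[Si](C)(C)C(C)(C)C)C#CCO[Si](C)(C)C(C)(C)C | intermediate
12 | C10 isovalerate of 11 | C=CC(O)[C@](O)(COC(=O)CC(C)C)[C@@H](CO[Si](C)(C)C(C)(C)C)C#CCO[Si](C)(C)C(C)(C)C | intermediate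
13 | cyclopentenyl 1,3‑diene (ring A) | C=C(CO[Si](C)(C)C(C)(C)C)C1=CC(O)[C@](O)(COC(=O)CC(C)C)[C@H]1CO[Si](C)(C)C(C)(C)C | intermediate
14 | primary alcohol from hydroboration | OCC(CO[Si](C)(C)C(C)(C)C)C1=CC(O)[C@](O)(COC(=O)CC(C)C)[C@H]1CO[Si](C)(C)C(C)(C)C | intermediate
15 | C11 acetate | CC(=O)OCC(CO[Si](C)(C)C(C)(C)C)C1=CC(O)[C@](O)(COC(=O)CC(C)C)[C@H]1CO[Si](C)(C)C(C)(C)C | intermediate
16 | tetraol | CC(=O)OCC(CO)C1=CC(O)[C@](O)(COC(=O)CC(C)C)[C@H]1CO | intermediate
17 | 7‑oxo lactol (1R,7R,7aS) | CC(=O)OCC1=CO[C@@H](O)[C@H]2C1=CC(=O)[C@]2(O)COC(=O)CC(C)C | intermediate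
18 | 7‑oxo 1‑O‑isovalerate (1S,7R,7aS) | CC(=O)OCC1=CO[C@@H](OC(=O)CC(C)C)[C@H]2C1=CC(=O)[C@]2(O)COC(=O)CC(C)C | intermediate
19 | [(1S,6S,7R,7aS)‑4‑(acetoxymethyl)‑6,7‑dihydroxy‑1‑(3‑methylbutanoyloxy)‑1,6,7,7a‑tetrahydrocyclopenta[c]pyran‑7‑yl]methyl 3‑methylbutanoate | CC(=O)OCC1=CO[C@@H](OC(=O)CC(C)C)[C@H]2C1=C[C@H](O)[C@]2(O)COC(=O)CC(C)C | target

## Step count
Total steps: 15. Longest linear sequence: 15, from 2‑butyne‑1,4‑diol; all coupling partners are purchased.

## Steps most likely to fail
1. **Step 13, oxidation/lactolisation cascade.**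
   - Risks: E1cB loss of the C11 acetate from the β‑acetoxy aldehyde, enolisation toward C9 (a C1=C9 regioisomeric lactol), and erosion of C9.
   - Fallback: bring C3 in already as an enol ether. Treat enyne 12 with butyl vinyl ether and Grubbs II, an enol‑ether/alkyne cross‑metathesis followed by RCM running through a Fischer carbene in "yne‑then‑ene" mode. The propargylic arm then becomes C11. Oxidise only C1 and C7, close ring B by acid‑catalysed vinylogous transacetalisation, and add the acetate after the ring is closed.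
2. **Step 15, last‑step ketone reduction.**
   - Risks: a sluggish, doubly vinylogous ester carbonyl, 1,4‑ or 1,6‑reduction, 10→7 isovaleryl migration, and attack on the wrong face.
   - Fallback: drop the late reset. Oxidise 9 to the epoxy enone and reduce it under catalyst control (CBS) to a single C7 carbinol, and carry that as its 7‑O‑TES ether. Then oxidise only C1 and C3, acylate the lactol directly in the non‑oxo series, and remove TES with buffered fluoride.
3. **Step 7, regioselective epoxide opening.**
   - Risks: attack at C8, semipinacol shift, or Payne scrambling.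
   - Fallback: reverse the polarity of the C8–C9 construction. Carry out conjugate alkynylation of 3‑(silyloxymethyl)furan‑2(5H)‑one (chiral Rh catalyst), then anti α‑hydroxylation of the enolate with a Davis oxaziridine; this gives the same trans O8/alkynyl relationship on a lactone. DIBAL reduction and then vinylMgBr converge on a triol of type 11.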